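The easy slip with a flask like this is to book every point of L the readings do not show as J, which nobody read.

all flasks: L 1.1 M

| run | D | remark | time |
|---|---|---|---|
| Saturday's | 0.55 M | the very flask that is asked about, followed so far |  |
| Wednesday's | 0.37 M | run made earlier |  |
| flask | 0.550 M |  | 12 d |

| run | time / d | L / % | G / % | X / % |
|---|---|---|---|---|
| Saturday's | 0.625 | 3.8 | 35.0 | 10.5 |
| Saturday's | 1.25 | 3.1 | 36.4 | 7.9 |
| Saturday's | 1.67 | 3.4 | 36.0 | 6.5 |
| Saturday's | 2.50 | 3.3 | 35.3 | 6.7 |
| Wednesday's | 0.417 | 6.0 | 40.2 | 10.7 |
| Wednesday's | 0.833 | 3.1 | 44.9 | 11.9 |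
| Wednesday's | 2.08 | 3.6 | 49.2 | 8.7 |
| Wednesday's | 5.00 | 4.0 | 49.7 | 6.7 |

(readings scatter by 0.5 percentage points)

- which holds at 12 d: what has brought the reaction to rest, or that it has not come to rest (it is still moving / all of L has reacted / forward and back rates have come level)
- share of the L used up at 12 d
- G at 12 d, in percent of the L charged
- X at 12 d, in percent of the L charged
- J at 12 d, in percent of the L charged

- the earlier runs were read with a standard deviation of 0.5 percentage points
- a reading or a percentage of G counts all its forms, free or not
- the reaction counts as stopped when no species that holds the L changes by six tenths of a point or more over the second half of the time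

So compare the runs before you reckon. At their last readings X reads 6.7 % on Saturday's run and 6.7 % on Wednesday's, and L reads 3.3 % and 4.0 %. G, however, reads 14 percentage points lower on Saturday's, while D's share of the L charged is 16 points higher. That is 0.880 of a point of G per point of D, so my rule of thumb, taken roughly, treats D as a limiting reagent that takes L one for one into something unread.

What remains is the free share, 50.0 %, which is one minus cD/cL of the charges. On Saturday's run L, G and X together read 45.3 % against this free share, which leaves about 4.7 points for J. Wednesday's run leaves 6 points, each reading carrying its scatter. I therefore commit to a J of about that size, and to G as the free share minus a part of 14.7 % for L, X and J, read off Saturday's last readings and held fixed. Once the free share has shrunk to that fixed part, the rule has no G left to give, and that is its border. In this flask the free share is 3.40 times as big.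

The forecast says forward and back rates have come level, with 96.6 % of L used up, G 35.2 %, X 6.3 % and J 55.1 %, on the ground that “J is taken by difference from the mass balance”; my J differs from its number.

In the flask at 12 d, forward and back rates have come level, with 96.6 % of L used up, G 33.4 %, X 6.76 % and J 6.42 %.

    G ⇌ X (K = 2.40, k = 1.40 × 10⁻⁵ s⁻¹)
    J ⇌ L (k = 2.60 × 10⁻⁵ s⁻¹)
    L + D → Z (k = 2.20 × 10⁻⁴ L mol⁻¹ s⁻¹)
    E ⇌ G, rate k4*(cs4 - [G]) while solid is left; crystals form when [G] > cs4 (solubility = 31.0 mM, k = 9.20 × 10⁻⁴ s⁻¹)
    X ⇌ J (K = 0.950, k = 3.20 × 10⁻⁵ s⁻¹)
    L ⇌ G (K = 0.820, k = 6.90 × 10⁻⁵ s⁻¹)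

In this flask at 12 d, L, G (its crystals E, 30.6 %, counted in), X and J add up to 50.0 % against the free share of 50.0 %, with Z at 50.0 %. D's half-life by its loss to Z at that time, 0.96 d, is shorter than 12 d, and 0.00520 % of D's own charge is left.

In the neighbour charged with 0.94 M of D, the free share is 14.5 %, level with the fixed part, so the rule has reached its border there. At 12.0 d that neighbour gives G 2.11 % with E at 0 %, and L 2.58 %, X 5.08 %, J 4.82 % and Z 85.4 %.

The numbers in the tables come from a simulation from invented constants; the scatter is artificial.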